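**Retrosynthetic overview**

1. Target 13 ← bis-pivalate 12 (ester methanolysis). 12 ← open precursor 11 by cutting the biaryl bond C2 (ring C)–C1' (ring B): the eight-membered oxocine ring D is closed last by a palladium-catalysed twofold C–H coupling, with no halogen or metal on either carbon.
2. 11 ← 3-iodochromone 4 + aryl 1,1-dimethylpropargyl ether 8 (Sonogashira coupling, then alkyne hydrogenation); the propargyl unit supplies the O–CMe2 carbon and both CH2 groups of ring D.
3. 4 ← acetophenone 1 (mono-pivalate, enaminone, iodocyclisation); 8 ← resorcinol 5 + 3-chloro-3-methylbut-1-yne 7.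
4. Ring order: rings A and B are bought, ring C (pyranone) is formed in step 2, ring D in step 7.
5. Enabling feature: with C3 alkylated, C2–H is the only C–H on ring C (next to O1, β-carbon of the vinylogous ester). On the 1,3-dioxygenated ring B, the carbon that becomes C1' is ortho to the tether oxygen and para to the second oxygen. The other reachable ortho carbon lies between both oxygens and is blocked, and the CH2–CH2–CMe2–O tether with its gem-dimethyl group holds the two C–H bonds together.

Key step: step 7

Remark: the target has no stereocentre and the biaryl axis of ring D is taken as conformationally mobile, so no stereocontrol is planned; "pivalate" means 2,2-dimethylpropanoate throughout.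

**Route**

Step 1
Reactants: 1 2',6'-dihydroxy-4'-methoxyacetophenone
Product: 2 2-acetyl-3-hydroxy-5-methoxyphenyl pivalate
Conditions: PivCl (1.05 equiv), Et3N (1.2 equiv), CH2Cl2, 0 °C
Reagents that add atoms: pivaloyl chloride, CC(C)(C)C(=O)Cl
Why: O-acylation of a symmetric 2,6-dihydroxyaryl ketone should stop at the mono-ester, because the remaining hydroxyl is held in a hydrogen bond to the ketone and is much less nucleophilic.

Step 2
Reactants: 2 2-acetyl-3-hydroxy-5-methoxyphenyl pivalate
Product: 4 3-iodo-7-methoxy-4-oxo-4H-chromen-5-yl pivalate, via enaminone 3 (not isolated)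
Conditions: DMF-DMA (2 equiv), toluene, 80 °C; evaporate; then I2 (1.5 equiv), CHCl3, rt; aq. Na2S2O3
Reagents that add atoms: N,N-dimethylformamide dimethyl acetal (DMF-DMA), COC(OC)N(C)C; iodine, II
Why: Condensation of the methyl ketone with the amide acetal gives the enaminone, and iodine-mediated cyclisation (α-iodination, attack of the free phenol on the iminium carbon, loss of Me2NH) is the standard construction of 3-iodochromones and closes ring C.

Step 3
Reactants: 5 resorcinol
Product: 6 3-hydroxyphenyl pivalate
Conditions: resorcinol (3 equiv), PivCl (1 equiv), Et3N (1.1 equiv), THF, 0 °C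
Reagents that add atoms: pivaloyl chloride, CC(C)(C)C(=O)Cl
Why: Statistical mono-acylation of a symmetric diphenol used in excess should give mainly the mono-ester, and the water-soluble surplus resorcinol is washed out.

Step 4
Reactants: 6 3-hydroxyphenyl pivalate; 7 3-chloro-3-methylbut-1-yne
Product: 8 3-[(2-methylbut-3-yn-2-yl)oxy]phenyl pivalate
Conditions: DBU (1.3 equiv), CuCl2·2H2O (1 mol %), MeCN, 0 °C
Reagents that add atoms: none
Why: Copper-catalysed propargylic etherification (substitution at the tertiary propargylic chloride through a copper acetylide/allenylidene) is the established way to make aryl 1,1-dimethylpropargyl ethers and avoids C-alkylation.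

Step 5
Reactants: 4 3-iodo-7-methoxy-4-oxo-4H-chromen-5-yl pivalate; 8 3-[(2-methylbut-3-yn-2-yl)oxy]phenyl pivalate
Product: 9 7-methoxy-3-{3-methyl-3-[3-(pivaloyloxy)phenoxy]but-1-yn-1-yl}-4-oxo-4H-chromen-5-yl pivalate
Conditions: PdCl2(PPh3)2 (3 mol %), CuI (5 mol %), Et3N (3 equiv), THF, degassed, rt
Reagents that add atoms: none
Why: Sonogashira coupling of 3-iodochromones with terminal alkynes is well precedented; a tertiary amine avoids conjugate addition to C2 of the chromone, and room temperature avoids propargyl Claisen rearrangement of the aryl ether.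

Step 6
Reactants: 9 7-methoxy-3-{3-methyl-3-[3-(pivaloyloxy)phenoxy]but-1-yn-1-yl}-4-oxo-4H-chromen-5-yl pivalate
Product: 11 7-methoxy-3-{3-methyl-3-[3-(pivaloyloxy)phenoxy]butyl}-4-oxo-4H-chromen-5-yl pivalate, via Z-alkene 10 (not isolated)
Conditions: H2 (4 atm), RhCl(PPh3)3 (10 mol %), toluene/EtOH, 40 °C
Reagents that add atoms: none
Why: Homogeneous rhodium-catalysed hydrogenation should reduce the alkyne by two syn additions of H2 while leaving the conjugated, trisubstituted C2=C3 bond of ring C and the tertiary C–O bond untouched, since no π-allyl species is formed on this catalyst.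

Step 7
Reactants: 11 7-methoxy-3-{3-methyl-3-[3-(pivaloyloxy)phenoxy]butyl}-4-oxo-4H-chromen-5-yl pivalate
Product: 12 cyclointegrin 5,4'-di-O-pivalate
Conditions: Pd(OAc)2 (20 mol %), AgOAc (3 equiv), CsOPiv (1 equiv), PivOH (5 equiv), 1,4-dioxane (0.01 M), 110 °C
Reagents that add atoms: none
Why: Pd(OPiv)2 formed in the flask should cleave the C2–H bond of ring C by concerted metalation–deprotonation, then metalate ring B ortho to the tethered oxygen through a nine-membered palladacycle, and C–C reductive elimination should give the biaryl bond and zerovalent palladium, which AgOAc returns to divalent palladium. The closest known reaction types are the palladium-catalysed dehydrogenative C2 arylation of chromones with simple arenes and the intramolecular palladium-catalysed twofold C–H coupling of tethered heteroarene–arene pairs that closes seven- and eight-membered rings. Ring D is the only ring closed, by C(sp2)–C(sp2) reductive elimination from the nine-membered palladacycle; should arene palladation come first, the same ring would arise by an 8-endo Heck-type insertion into C2=C3 and loss of HPd through the palladium enolate. No stereocentre is formed. The step needs site selectivity on ring B and ring closure over intermolecular coupling: of the two carbons ortho to the ether oxygen, the one between the two oxygen substituents is shielded, the carbon para to the ether oxygen cannot reach C2, and high dilution with the gem-dimethyl group favours cyclisation. Pivalates were chosen because they carry no aryl C–H bond and do not exchange in PivOH, so no dehydrogenative cyclisation onto a protecting group can compete.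

Step 8
Reactants: 12 cyclointegrin 5,4'-di-O-pivalate
Product: 13 cyclointegrin
Conditions: K2CO3 (0.3 equiv), MeOH/THF, 40 °C; aq. NH4Cl
Reagents that add atoms: none
Why: Base-catalysed transesterification cleaves both aryl pivalates, while the tertiary alkyl aryl ether, which would be at risk under acidic deprotection, and the 2-aryl-3-alkylchromone are stable to mild base.

**Compound list**

1 | 2',6'-dihydroxy-4'-methoxyacetophenone | CC(=O)c1c(O)cc(OC)cc1O | starting material
2 | 2-acetyl-3-hydroxy-5-methoxyphenyl pivalate | CC(=O)c1c(O)cc(OC)cc1OC(=O)C(C)(C)C | intermediate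
3 | 2-[(E)-3-(dimethylamino)acryloyl]-3-hydroxy-5-methoxyphenyl pivalate (enaminone, not isolated) | CN(C)/C=C/C(=O)c1c(O)cc(OC)cc1OC(=O)C(C)(C)C | intermediate
4 | 3-iodo-7-methoxy-4-oxo-4H-chromen-5-yl pivalate | COc1cc(OC(=O)C(C)(C)C)c2c(=O)c(I)coc2c1 | intermediate
5 | resorcinol | Oc1cccc(O)c1 | starting material
6 | 3-hydroxyphenyl pivalate | CC(C)(C)C(=O)Oc1cccc(O)c1 | intermediate
7 | 3-chloro-3-methylbut-1-yne | C#CC(C)(C)Cl | starting material
8 | 3-[(2-methylbut-3-yn-2-yl)oxy]phenyl pivalate | C#CC(C)(C)Oc1cccc(OC(=O)C(C)(C)C)c1 | intermediate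
9 | 7-methoxy-3-{3-methyl-3-[3-(pivaloyloxy)phenoxy]but-1-yn-1-yl}-4-oxo-4H-chromen-5-yl pivalate | COc1cc(OC(=O)C(C)(C)C)c2c(=O)c(C#CC(C)(C)Oc3cccc(OC(=O)C(C)(C)C)c3)coc2c1 | intermediate
10 | 7-methoxy-3-{(Z)-3-methyl-3-[3-(pivaloyloxy)phenoxy]but-1-en-1-yl}-4-oxo-4H-chromen-5-yl pivalate (not isolated) | COc1cc(OC(=O)C(C)(C)C)c2c(=O)c(/C=C\C(C)(C)Oc3cccc(OC(=O)C(C)(C)C)c3)coc2c1 | intermediate
11 | 7-methoxy-3-{3-methyl-3-[3-(pivaloyloxy)phenoxy]butyl}-4-oxo-4H-chromen-5-yl pivalate | COc1cc(OC(=O)C(C)(C)C)c2c(=O)c(CCC(C)(C)Oc3cccc(OC(=O)C(C)(C)C)c3)coc2c1 | intermediate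
12 | cyclointegrin 5,4'-di-O-pivalate | COc1cc(OC(=O)C(C)(C)C)c2c(=O)c3c(oc2c1)-c1ccc(OC(=O)C(C)(C)C)cc1OC(C)(C)CC3 | intermediate
13 | cyclointegrin | COc1cc(O)c2c(=O)c3c(oc2c1)-c1ccc(O)cc1OC(C)(C)CC3 | target

**Step count and risks**

Total step count: 8. Longest linear sequence: 6 steps (steps 1, 2, 5, 6, 7, 8 from 1; equally steps 3 to 8 from 5).

Steps most likely to fail:

1. Step 7. Closure of the eight-membered ring may be slower than intermolecular coupling or protodepalladation, and the tertiary aryl ether may ionise in hot carboxylic acid. The fallback fixes the site on ring B with a halogen and uses a non-oxidative zerovalent-palladium cycle; it sets out from 6 and comes back at 12. Ortho-selective bromination of 6 (NBS, iPr2NH cat., CH2Cl2, 0 °C) should give 4-bromo-3-hydroxyphenyl pivalate F1. Propargylation with 7 under the conditions of step 4 should give 4-bromo-3-[(2-methylbut-3-yn-2-yl)oxy]phenyl pivalate F2. Sonogashira coupling with 4 at room temperature, where the C–I bond reacts and the C–Br bond is kept, should give the bromo alkyne F3. Hydrogenation as in step 6 through the bromo Z-alkene F4 (not isolated) should give the bromo alkane F5. Intramolecular direct arylation of the chromone C2–H (Pd(OAc)2, PCy3·HBF4, K2CO3, PivOH 30 mol %, DMA, 110 °C) should then give 12.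

2. Step 6. The hindered alkyne may stall at the alkene stage, or forcing conditions may reduce C2=C3 of ring C or cleave the C–O bond. The fallback makes the C3–CH2 bond on a saturated chain; it sets out from 8 and comes back at 11. Semi-hydrogenation of 8 (H2, Pd/CaCO3 poisoned with Pb(OAc)2, quinoline, EtOAc) should give 3-[(2-methylbut-3-en-2-yl)oxy]phenyl pivalate F6. Hydroboration with 9-BBN-H (THF, rt) should give the primary alkylborane F7 (not isolated). B-alkyl Suzuki–Miyaura coupling with 4 (PdCl2(dppf), AsPh3, Cs2CO3, DMF/THF/H2O, rt) should give 11; the aryl pivalates are expected to survive at room temperature.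

3. Step 2. Methoxide released from the amide acetal may cleave the aryl pivalate, followed by O-methylation. The fallback introduces the ester only after ring C is made; it sets out from 1 and comes back at 4. Mono-benzylation of 1 (BnBr 1 equiv, K2CO3, acetone) should give 1-[2-(benzyloxy)-6-hydroxy-4-methoxyphenyl]ethan-1-one F8. DMF-DMA, then I2 as in step 2, through the benzyl enaminone F9 (not isolated), should give 5-(benzyloxy)-3-iodo-7-methoxy-4H-chromen-4-one F10. Chelation-assisted debenzylation at O-5 (BCl3, CH2Cl2, −78 °C) should give 5-hydroxy-3-iodo-7-methoxy-4H-chromen-4-one F11. Pivaloylation (PivCl, Et3N, DMAP, CH2Cl2) should give 4.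

**Further compounds**

F1 | step 7 | 4-bromo-3-hydroxyphenyl pivalate | CC(C)(C)C(=O)Oc1ccc(Br)c(O)c1
F2 | step 7 | 4-bromo-3-[(2-methylbut-3-yn-2-yl)oxy]phenyl pivalate | C#CC(C)(C)Oc1cc(OC(=O)C(C)(C)C)ccc1Br
F3 | step 7 | 3-{3-[2-bromo-5-(pivaloyloxy)phenoxy]-3-methylbut-1-yn-1-yl}-7-methoxy-4-oxo-4H-chromen-5-yl pivalate | COc1cc(OC(=O)C(C)(C)C)c2c(=O)c(C#CC(C)(C)Oc3cc(OC(=O)C(C)(C)C)ccc3Br)coc2c1
F4 | step 7 | 3-{(Z)-3-[2-bromo-5-(pivaloyloxy)phenoxy]-3-methylbut-1-en-1-yl}-7-methoxy-4-oxo-4H-chromen-5-yl pivalate | COc1cc(OC(=O)C(C)(C)C)c2c(=O)c(/C=C\C(C)(C)Oc3cc(OC(=O)C(C)(C)C)ccc3Br)coc2c1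
F5 | step 7 | 3-{3-[2-bromo-5-(pivaloyloxy)phenoxy]-3-methylbutyl}-7-methoxy-4-oxo-4H-chromen-5-yl pivalate | COc1cc(OC(=O)C(C)(C)C)c2c(=O)c(CCC(C)(C)Oc3cc(OC(=O)C(C)(C)C)ccc3Br)coc2c1
F6 | step 6 | 3-[(2-methylbut-3-en-2-yl)oxy]phenyl pivalate | C=CC(C)(C)Oc1cccc(OC(=O)C(C)(C)C)c1
F7 | step 6 | 3-{[4-(9-borabicyclo[3.3.1]nonan-9-yl)-2-methylbutan-2-yl]oxy}phenyl pivalate | CC(C)(CCB1C2CCCC1CCC2)Oc1cccc(OC(=O)C(C)(C)C)c1
F8 | step 2 | 1-[2-(benzyloxy)-6-hydroxy-4-methoxyphenyl]ethan-1-one | CC(=O)c1c(O)cc(OC)cc1OCc1ccccc1
F9 | step 2 | (E)-1-[2-(benzyloxy)-6-hydroxy-4-methoxyphenyl]-3-(dimethylamino)prop-2-en-1-one | CN(C)/C=C/C(=O)c1c(O)cc(OC)cc1OCc1ccccc1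
F10 | step 2 | 5-(benzyloxy)-3-iodo-7-methoxy-4H-chromen-4-one | COc1cc(OCc2ccccc2)c2c(=O)c(I)coc2c1
F11 | step 2 | 5-hydroxy-3-iodo-7-methoxy-4H-chromen-4-one | COc1cc(O)c2c(=O)c(I)coc2c1
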